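**Retrosynthetic overview**

1. Target 19 ← hydrogenolysis of six benzyl ethers ← acylation of the only free phenol (O3' of ring B) of a 5,7,4'-tri-O-benzyl catechin with tri-O-benzylgalloyl chloride.
2. The C3 hydroxyl and both stereocentres (C2, C3) ← one reagent-controlled syn hydroboration–oxidation of the C2=C3 bond of an achiral flav-2-ene (2-aryl-4H-chromene); C2 is carried at the ketone oxidation level until then.
3. Flav-2-ene ← convergent [3+3] annulation that forms C4–C3 and O1–C8a in one flask: the enolate of a ring B acetophenone (O1–C2=C3, an O,C-dinucleophile) plus a ring A 2-bromobenzyl bromide (C4 and C8a, a 1,3-dielectrophile).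
4. Enabling feature: C2 bears both the ring oxygen O1 and ring B, so O1–C2–C3 is the enolate of an aryl methyl ketone. C8a is meta to both ring A oxygens (on C5 and C7), so its C–Br bond stays reactive; closure through oxygen gives six-membered ring C, whereas closure through C3 would give a four-membered ring.
5. Ring order: rings A and B and the galloyl ring are bought as arenes; ring C is the only ring formed (step 7).

Key step: step 7

Remark: flavan numbering is used (O1, C2, C3, C4, C4a, C5 to C8, C8a; ring B primed). The target is taken as the (2R,3S) isomer with the galloyl ester on O3'. IpcBH2 means monoisopinocampheylborane prepared from (+)-α-pinene, C[C@H]1[C@H](B)C[C@@H]2C[C@H]1C2(C)C, used as a freshly prepared solution.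

**Route**

Step 1
Reactants: 1 5-bromobenzene-1,3-diol
Product: 2 1,3-bis(benzyloxy)-5-bromobenzene
Conditions: BnBr (2.2 equiv), K2CO3, DMF, rt
Reagents that add atoms: benzyl bromide, BrCc1ccccc1
Why: Williamson ether synthesis in which both phenoxides are benzylated by SN2, giving ethers that should survive every later step and leave together in the final hydrogenolysis.

Step 2
Reactants: 2 1,3-bis(benzyloxy)-5-bromobenzene
Product: 4 2,4-bis(benzyloxy)-6-bromobenzaldehyde, via iminium salt 3 (not isolated)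
Conditions: POCl3, DMF, 0 to 70 °C; then H2O, 0 °C to rt
Reagents that add atoms: N,N-dimethylformamide, CN(C)C=O; water, O
Why: Vilsmeier–Haack formylation in which the chloroiminium electrophile should attack the position between bromine and one benzyloxy group (para to the other), which is less hindered than the site between the two benzyloxy groups, and hydrolysis of the iminium salt releases the aldehyde.

Step 3
Reactants: 4 2,4-bis(benzyloxy)-6-bromobenzaldehyde
Product: 5 [2,4-bis(benzyloxy)-6-bromophenyl]methanol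
Conditions: NaBH4, THF/MeOH, 0 °C
Reagents that add atoms: none
Why: Borohydride reduction of the aldehyde to the benzylic alcohol, which leaves the aryl bromide and the benzyl ethers untouched.

Step 4
Reactants: 5 [2,4-bis(benzyloxy)-6-bromophenyl]methanol
Product: 6 1,5-bis(benzyloxy)-3-bromo-2-(bromomethyl)benzene
Conditions: PBr3, Et2O, 0 °C; crude bromide used at once
Reagents that add atoms: phosphorus tribromide, BrP(Br)Br
Why: Conversion of the alcohol into the bromide through a phosphite ester and SN2 displacement by bromide, run cold and without storage because the electron-rich benzylic bromide is prone to self-alkylation.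

Step 5
Reactants: 7 1-(3,4-dihydroxyphenyl)ethanone
Product: 8 1-[4-(benzyloxy)-3-hydroxyphenyl]ethanone
Conditions: BnBr (1.0 equiv), NaHCO3, NaI (cat.), DMF, 40 °C
Reagents that add atoms: benzyl bromide, BrCc1ccccc1
Why: Regioselective Williamson etherification, since only the hydroxyl para to the acetyl group is acidic enough to be ionised by NaHCO3, which leaves the future galloylation site O3' free.

Step 6
Reactants: 8 1-[4-(benzyloxy)-3-hydroxyphenyl]ethanone
Product: 9 1-[4-(benzyloxy)-3-(methoxymethoxy)phenyl]ethanone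
Conditions: MOMCl, iPr2NEt, CH2Cl2, 0 °C to rt
Reagents that add atoms: chloromethyl methyl ether, COCCl
Why: Alkylation of the phenol to its methoxymethyl acetal, a group stable to strong base, palladium catalysis and hydroboration–oxidation yet removable by mild acid in the presence of benzyl ethers.

Step 7
Reactants: 9 1-[4-(benzyloxy)-3-(methoxymethoxy)phenyl]ethanone; 6 1,5-bis(benzyloxy)-3-bromo-2-(bromomethyl)benzene
Product: 12 5,7-bis(benzyloxy)-2-[4-(benzyloxy)-3-(methoxymethoxy)phenyl]-4H-chromene, via lithium enolate 10 (not isolated), via bromo ketone 11 (not isolated)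
Conditions: LiN(SiMe3)2 (1.05 equiv), THF, -78 °C; 6 (1.0 equiv), -78 to 0 °C; solvent switch to toluene; Pd2(dba)3 (2.5 mol %), DPEphos (6 mol %), NaOtBu (1.4 equiv), 90 °C, high dilution
Reagents that add atoms: none
Why: The lithium enolate of 9 is C-benzylated by the benzylic bromide of 6 (SN2), which forms the C4–C3 bond and gives bromo ketone 11; after the solvent switch, NaOtBu regenerates the enolate, zerovalent palladium inserts into the C8a–Br bond, the enolate binds through oxygen and C–O reductive elimination forms the O1–C8a bond together with the C2=C3 enol ether. The closest known reaction types are ketone enolate alkylation, the palladium-catalysed intramolecular O-arylation of ketone enolates by ortho-bromoaryl groups used for benzofurans, and the copper-catalysed C-benzylation/O-arylation annulation of 2-bromobenzyl bromides with 1,3-dicarbonyl compounds to 4H-chromenes. Ring C closes by intramolecular O-arylation through a seven-membered aryl palladium O-enolate, the six-membered O-closure being the only unstrained option because arylation at C3 would give a benzocyclobutene. No stereocentre is created, as the step delivers the achiral flav-2-ene whose C2=C3 bond is the handle for step 8. The selectivities needed are mono- over di-benzylation (kinetic lithium enolate, low temperature, one equivalent of 6), discrimination between the two C–Br bonds (the benzylic one reacts by SN2 at low temperature, the aryl one only under palladium catalysis) and intra- over intermolecular arylation (dilution).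

Step 8
Reactants: 12 5,7-bis(benzyloxy)-2-[4-(benzyloxy)-3-(methoxymethoxy)phenyl]-4H-chromene
Product: 14 (2R,3S)-5,7-bis(benzyloxy)-2-[4-(benzyloxy)-3-(methoxymethoxy)phenyl]-3,4-dihydro-2H-chromen-3-ol, via dialkylborane 13 (not isolated)
Conditions: IpcBH2 from (+)-α-pinene (1.2 equiv), THF, -25 °C; then NaOH, H2O2, H2O, 0 °C to rt
Reagents that add atoms: hydrogen peroxide, OO
Why: Asymmetric hydroboration–oxidation in which boron adds to C3 (β to O1 and remote from the aryl-bearing carbon) and hydrogen to C2 on the same face, so that the 2,3-trans relationship follows from syn addition, the alkene face is chosen by the isopinocampheyl group in the sense known for 1-arylcycloalkenes (corresponding to 2R,3S here), and oxidation of the C–B bond proceeds with retention.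

Step 9
Reactants: 14 (2R,3S)-5,7-bis(benzyloxy)-2-[4-(benzyloxy)-3-(methoxymethoxy)phenyl]-3,4-dihydro-2H-chromen-3-ol
Product: 15 (2R,3S)-5,7-bis(benzyloxy)-2-[4-(benzyloxy)-3-hydroxyphenyl]-3,4-dihydro-2H-chromen-3-ol
Conditions: HCl (2 M aq, cat.), MeOH/THF, 40 °C
Reagents that add atoms: none
Why: Acid-catalysed acetal cleavage (transacetalisation to methanol) that should free the O3' phenol under conditions too mild to ionise the C2–O1 bond or touch the benzyl ethers.

Step 10
Reactants: 16 3,4,5-tris(benzyloxy)benzoic acid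
Product: 17 3,4,5-tris(benzyloxy)benzoyl chloride
Conditions: (COCl)2, DMF (cat.), CH2Cl2, 0 °C to rt; concentrated and used crude
Reagents that add atoms: oxalyl chloride, ClC(=O)C(Cl)=O
Why: Acid chloride formation through the chloroiminium species generated from catalytic DMF, with only gaseous by-products.

Step 11
Reactants: 15 (2R,3S)-5,7-bis(benzyloxy)-2-[4-(benzyloxy)-3-hydroxyphenyl]-3,4-dihydro-2H-chromen-3-ol; 17 3,4,5-tris(benzyloxy)benzoyl chloride
Product: 18 2-(benzyloxy)-5-[(2R,3S)-5,7-bis(benzyloxy)-3-hydroxy-3,4-dihydro-2H-chromen-2-yl]phenyl 3,4,5-tris(benzyloxy)benzoate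
Conditions: Et3N (1.2 equiv), CH2Cl2, -20 to 0 °C, no acyl-transfer catalyst
Reagents that add atoms: none
Why: Chemoselective O-acylation in which the phenol, ionised by the amine, should be acylated far faster than the hindered neutral secondary C3 alcohol in the absence of an acyl-transfer catalyst, and the 4'-benzyl ether fixes the ester on O3'.

Step 12
Reactants: 18 2-(benzyloxy)-5-[(2R,3S)-5,7-bis(benzyloxy)-3-hydroxy-3,4-dihydro-2H-chromen-2-yl]phenyl 3,4,5-tris(benzyloxy)benzoate
Product: 19 2-hydroxy-5-[(2R,3S)-3,5,7-trihydroxy-3,4-dihydro-2H-chromen-2-yl]phenyl 3,4,5-trihydroxybenzoate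
Conditions: H2 (1 atm), Pd(OH)2/C, THF/MeOH, rt, neutral
Reagents that add atoms: none
Why: Catalytic hydrogenolysis of all six benzyl ethers under neutral conditions, which should leave the aryl ester, the C2–O1 bond and both stereocentres intact and avoid base-induced acyl shift to O4'.

**Compound list**

1 | 5-bromobenzene-1,3-diol | Oc1cc(O)cc(Br)c1 | starting material
2 | 1,3-bis(benzyloxy)-5-bromobenzene | Brc1cc(OCc2ccccc2)cc(OCc2ccccc2)c1 | intermediate
3 | N-[2,4-bis(benzyloxy)-6-bromobenzylidene]-N-methylmethanaminium dichlorophosphate | C[N+](C)=Cc1c(Br)cc(OCc2ccccc2)cc1OCc1ccccc1.[O-]P(=O)(Cl)Cl | intermediate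
4 | 2,4-bis(benzyloxy)-6-bromobenzaldehyde | O=Cc1c(Br)cc(OCc2ccccc2)cc1OCc1ccccc1 | intermediate
5 | [2,4-bis(benzyloxy)-6-bromophenyl]methanol | OCc1c(Br)cc(OCc2ccccc2)cc1OCc1ccccc1 | intermediate
6 | 1,5-bis(benzyloxy)-3-bromo-2-(bromomethyl)benzene | BrCc1c(Br)cc(OCc2ccccc2)cc1OCc1ccccc1 | intermediate
7 | 1-(3,4-dihydroxyphenyl)ethanone | CC(=O)c1ccc(O)c(O)c1 | starting material
8 | 1-[4-(benzyloxy)-3-hydroxyphenyl]ethanone | CC(=O)c1ccc(OCc2ccccc2)c(O)c1 | intermediate
9 | 1-[4-(benzyloxy)-3-(methoxymethoxy)phenyl]ethanone | CC(=O)c1ccc(OCc2ccccc2)c(OCOC)c1 | intermediate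
10 | lithium 1-[4-(benzyloxy)-3-(methoxymethoxy)phenyl]ethenolate | [Li+].[O-]C(=C)c1ccc(OCc2ccccc2)c(OCOC)c1 | intermediate
11 | 3-[2,4-bis(benzyloxy)-6-bromophenyl]-1-[4-(benzyloxy)-3-(methoxymethoxy)phenyl]propan-1-one | O=C(CCc1c(Br)cc(OCc2ccccc2)cc1OCc1ccccc1)c1ccc(OCc2ccccc2)c(OCOC)c1 | intermediate
12 | 5,7-bis(benzyloxy)-2-[4-(benzyloxy)-3-(methoxymethoxy)phenyl]-4H-chromene | COCOc1cc(C2=CCc3c(OCc4ccccc4)cc(OCc4ccccc4)cc3O2)ccc1OCc1ccccc1 | intermediate
13 | isopinocampheyl{2,3-trans-5,7-bis(benzyloxy)-2-[4-(benzyloxy)-3-(methoxymethoxy)phenyl]-3,4-dihydro-2H-chromen-3-yl}borane, boron on the face that later carries the C3 hydroxyl | COCOc1cc([C@H]2Oc3cc(OCc4ccccc4)cc(OCc4ccccc4)c3C[C@@H]2B[C@@H]2C[C@@H]3C[C@H]([C@H]2C)C3(C)C)ccc1OCc1ccccc1 | intermediate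
14 | (2R,3S)-5,7-bis(benzyloxy)-2-[4-(benzyloxy)-3-(methoxymethoxy)phenyl]-3,4-dihydro-2H-chromen-3-ol | COCOc1cc([C@H]2Oc3cc(OCc4ccccc4)cc(OCc4ccccc4)c3C[C@@H]2O)ccc1OCc1ccccc1 | intermediate
15 | (2R,3S)-5,7-bis(benzyloxy)-2-[4-(benzyloxy)-3-hydroxyphenyl]-3,4-dihydro-2H-chromen-3-ol | Oc1cc([C@H]2Oc3cc(OCc4ccccc4)cc(OCc4ccccc4)c3C[C@@H]2O)ccc1OCc1ccccc1 | intermediate
16 | 3,4,5-tris(benzyloxy)benzoic acid | OC(=O)c1cc(OCc2ccccc2)c(OCc2ccccc2)c(OCc2ccccc2)c1 | starting material
17 | 3,4,5-tris(benzyloxy)benzoyl chloride | ClC(=O)c1cc(OCc2ccccc2)c(OCc2ccccc2)c(OCc2ccccc2)c1 | intermediate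
18 | 2-(benzyloxy)-5-[(2R,3S)-5,7-bis(benzyloxy)-3-hydroxy-3,4-dihydro-2H-chromen-2-yl]phenyl 3,4,5-tris(benzyloxy)benzoate | O=C(Oc1cc([C@H]2Oc3cc(OCc4ccccc4)cc(OCc4ccccc4)c3C[C@@H]2O)ccc1OCc1ccccc1)c1cc(OCc2ccccc2)c(OCc2ccccc2)c(OCc2ccccc2)c1 | intermediate
19 | 2-hydroxy-5-[(2R,3S)-3,5,7-trihydroxy-3,4-dihydro-2H-chromen-2-yl]phenyl 3,4,5-trihydroxybenzoate | O=C(Oc1cc([C@H]2Oc3cc(O)cc(O)c3C[C@@H]2O)ccc1O)c1cc(O)c(O)c(O)c1 | target

**Step count and risks**

Total step count: 12. Longest linear sequence: 9 steps (1, 2, 3, 4, 7, 8, 9, 11, 12).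

Steps most likely to fail:

Step 7. Three processes could go wrong: proton exchange between enolate and product leading to double benzylation, self-alkylation of the electron-rich benzylic bromide before it is consumed, and β-hydride elimination from a carbon-bound palladium enolate (hydrodebromination) competing with C–O reductive elimination. The fallback builds the C4–C3 bond by condensation and 1,4-reduction instead of alkylation and avoids bromide 6 altogether. It sets out from aldehyde 4 and ketone 9: Claisen–Schmidt condensation (KOH, EtOH/THF, rt) should give (E)-3-[2,4-bis(benzyloxy)-6-bromophenyl]-1-[4-(benzyloxy)-3-(methoxymethoxy)phenyl]prop-2-en-1-one F1. Conjugate reduction with [(Ph3P)CuH]6 (toluene, rt, aqueous work-up), which should leave the aryl bromide alone, then returns to the route at bromo ketone 11, now isolated and purified. Compound 11 is closed to 12 in a separate O-arylation (Pd2(dba)3, DPEphos, NaOtBu, toluene, 90 °C, or CuI, 1,10-phenanthroline, Cs2CO3).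

Step 8. The chiral borane may discriminate poorly between the faces of an enol ether flanked by fused ring A, and the β-aryloxy borane may ring-open by β-elimination before oxidation. The fallback replaces reagent control by resolution. It sets out from 12: BH3·SMe2 (THF, 0 °C) followed at once by NaOH/H2O2 should give 14 together with its enantiomer (2S,3R)-5,7-bis(benzyloxy)-2-[4-(benzyloxy)-3-(methoxymethoxy)phenyl]-3,4-dihydro-2H-chromen-3-ol F2. Steglich esterification of the mixture with (S)-2-methoxy-2-phenylacetic acid (DCC, DMAP cat., CH2Cl2, 0 °C) gives the diastereomeric esters (2R,3S)-chromen-3-yl (S)-2-methoxy-2-phenylacetate F3 and (2S,3R)-chromen-3-yl (S)-2-methoxy-2-phenylacetate F4, to be separated by chromatography or crystallisation. Saponification of F3 (LiOH, THF/H2O, rt) returns to the route at 14.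

Step 11. The secondary C3 hydroxyl may be acylated in competition with the phenol, giving bis-ester or the wrong mono-ester. The fallback removes the need for chemoselectivity by protecting C3–OH. It sets out from 14: NaH, BnBr, DMF (0 °C to rt) gives (2R,3S)-3,5,7-tris(benzyloxy)-2-[4-(benzyloxy)-3-(methoxymethoxy)phenyl]-3,4-dihydro-2H-chromene F5. Acidic removal of the methoxymethyl group (HCl cat., MeOH/THF, 40 °C) gives 2-(benzyloxy)-5-[(2R,3S)-3,5,7-tris(benzyloxy)-3,4-dihydro-2H-chromen-2-yl]phenol F6, in which the phenol is the only hydroxyl. Acylation with 17 (Et3N, DMAP cat., CH2Cl2) gives 2-(benzyloxy)-5-[(2R,3S)-3,5,7-tris(benzyloxy)-3,4-dihydro-2H-chromen-2-yl]phenyl 3,4,5-tris(benzyloxy)benzoate F7. Hydrogenolysis of its seven benzyl ethers (H2, Pd(OH)2/C, THF/MeOH) returns to the route at target 19.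

**Further compounds**

F1 | step 7 | (E)-3-[2,4-bis(benzyloxy)-6-bromophenyl]-1-[4-(benzyloxy)-3-(methoxymethoxy)phenyl]prop-2-en-1-one | O=C(/C=C/c1c(Br)cc(OCc2ccccc2)cc1OCc1ccccc1)c1ccc(OCc2ccccc2)c(OCOC)c1
F2 | step 8 | (2S,3R)-5,7-bis(benzyloxy)-2-[4-(benzyloxy)-3-(methoxymethoxy)phenyl]-3,4-dihydro-2H-chromen-3-ol | COCOc1cc([C@@H]2Oc3cc(OCc4ccccc4)cc(OCc4ccccc4)c3C[C@H]2O)ccc1OCc1ccccc1
F3 | step 8 | (2R,3S)-5,7-bis(benzyloxy)-2-[4-(benzyloxy)-3-(methoxymethoxy)phenyl]-3,4-dihydro-2H-chromen-3-yl (S)-2-methoxy-2-phenylacetate | COCOc1cc([C@H]2Oc3cc(OCc4ccccc4)cc(OCc4ccccc4)c3C[C@@H]2OC(=O)[C@@H](OC)c2ccccc2)ccc1OCc1ccccc1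
F4 | step 8 | (2S,3R)-5,7-bis(benzyloxy)-2-[4-(benzyloxy)-3-(methoxymethoxy)phenyl]-3,4-dihydro-2H-chromen-3-yl (S)-2-methoxy-2-phenylacetate | COCOc1cc([C@@H]2Oc3cc(OCc4ccccc4)cc(OCc4ccccc4)c3C[C@H]2OC(=O)[C@@H](OC)c2ccccc2)ccc1OCc1ccccc1
F5 | step 11 | (2R,3S)-3,5,7-tris(benzyloxy)-2-[4-(benzyloxy)-3-(methoxymethoxy)phenyl]-3,4-dihydro-2H-chromene | COCOc1cc([C@H]2Oc3cc(OCc4ccccc4)cc(OCc4ccccc4)c3C[C@@H]2OCc2ccccc2)ccc1OCc1ccccc1
F6 | step 11 | 2-(benzyloxy)-5-[(2R,3S)-3,5,7-tris(benzyloxy)-3,4-dihydro-2H-chromen-2-yl]phenol | Oc1cc([C@H]2Oc3cc(OCc4ccccc4)cc(OCc4ccccc4)c3C[C@@H]2OCc2ccccc2)ccc1OCc1ccccc1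
F7 | step 11 | 2-(benzyloxy)-5-[(2R,3S)-3,5,7-tris(benzyloxy)-3,4-dihydro-2H-chromen-2-yl]phenyl 3,4,5-tris(benzyloxy)benzoate | O=C(Oc1cc([C@H]2Oc3cc(OCc4ccccc4)cc(OCc4ccccc4)c3C[C@@H]2OCc2ccccc2)ccc1OCc1ccccc1)c1cc(OCc2ccccc2)c(OCc2ccccc2)c(OCc2ccccc2)c1
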